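## Analysis of the target

Target 33 is a 2-methyl-1,4-benzoquinone joined through one methylene to C5 of a trans-decalin. Decalin numbering is used for all compounds below, also the monocyclic ones: C1 carries the CH2CH2CO2H chain, C2 the exocyclic C=C(CH3)2, C4a is the ring-fusion CH, C5 the quaternary carbon with CH3 and the quinonylmethyl group, C6 a CH–CH3, C8a the angular C–CH3. Ring A is C1–C4/C4a/C8a and ring B is C4a/C5–C8/C8a. Five stereocentres run in an unbroken row C1–C8a–C4a–C5–C6, and two of them (C5, C8a) are quaternary and 1,3-related. The methyl groups on C5 and C8a are syn-diaxial on one face and H-4a lies on the other (trans fusion). The C6 methyl is axial and anti to the C5 methyl, and the C1 chain is equatorial and cis to the C8a methyl. The quinone tolerates neither base, nucleophiles nor reductants, so it is carried as its dimethyl ether and set free last. The tetrasubstituted alkene can migrate under protic acid, and H-1 is allylic. The hard points are the congested C5/C8a pair, the exact position of the alkene, and the C1 configuration: an equatorial C1 substituent next to an isopropylidene group suffers allylic strain, so C1 cannot be corrected by equilibration and must be set in a kinetically controlled C–C bond formation. The strategy rests on the pair C2(=C(CH3)2)–C1(H)(chain): this is what remains when a C(SiMe3)=C(CH3)2 unit attacks an allyl cation through its silicon-bearing carbon and then loses silicon.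

## Retrosynthetic reasoning

**Quinone (33 from 32).** The two quinone C=O groups are traced back to the aryl methyl ethers of 32. Oxidative demethylation is placed last because the quinone would not survive hydrazine, hot alkali, organometallics or Lewis acids.

**C8 methylene (32 from 30).** The C8 carbonyl of 30 has served its purpose: it supplied the enolate chemistry that built C8a and the acceptor that brought in the C6 methyl. It is removed by Wolff–Kishner reduction. The reduction is placed after the acid chain is complete. In 28, H on the vinyl-bearing carbon is doubly allylic, and hot alkali would move the 1,4-diene into conjugation. In 30 only an isolated tetrasubstituted alkene remains.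

**Acid chain (30 from 29 from 28).** The bond between the second chain carbon and the carboxyl carbon is cut. The vinyl group of 28 is exactly what an allyl cation leaves behind, and linear hydroformylation followed by aldehyde oxidation adds the missing carbon at the right oxidation level without a protecting group.

**Ring A (28 from 27), the key disconnection.** The C1–C2 bond is cut. Forward, the allylic carbinol on the carbon attached to C8a is ionised and the vinylsilane closes ring A. This cut is chosen because one bond formation delivers the ring, the alkene in a position fixed by silicon, and the last stereocentre. An olefination or elimination next to C1 could not guarantee the alkene position.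

**C6 methyl (27 from 25 from 24).** The C6–CH3 bond is cut. The enone arm left over from the dienone is the acceptor for a methyl conjugate addition. With the C8a quaternary centre already in place the half-chair is locked, so axial attack anti to the axial C5 methyl gives the required C6 configuration. The aldol hydroxyl is silylated only for this step.

**C8a (24 from 21 and 22; 21 from 19).** The C8a–C1 bond (aldol with acrolein 22) and the C8a–CH3 bond (methylation) are cut. In enone 19, C8a is the only enolisable position because C5 is quaternary. Both bonds are therefore made regiospecifically from the cross-conjugated dienolate, and no regioselective enolisation of a saturated ketone is needed. Methyl goes in first so that acrolein, entering anti to the C4a side chain, leaves the methyl cis to that chain.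

**C4a side chain (19 from 11 and 16).** The C4a–C4 bond is cut. Dienone 11 is achiral, and one catalytic desymmetrising conjugate addition of the Grignard reagent 17 (from bromide 16) sets C4a and C5 together. This is the only step that introduces absolute configuration.

**Ring B (11 from 9 from 5 and 6).** Enone 9 is cut at the bond from C5 to one neighbouring ring carbon (Michael addition) and at the C=C on the other side (aldol condensation). This is the standard annulation of an α-branched aldehyde with methyl vinyl ketone 6, and the aldehyde α-carbon becomes C5. Dehydrogenation then gives 11.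

**Aldehyde 5 (from 3 and 4; 3 from 2 from 1).** The aryl–CH2 bond is cut. A Heck reaction of iodide 3 with the allylic alcohol 4 gives the α-methyl aldehyde directly. The substitution pattern of the arene comes from phenol 1 by ortho-iodination and O-methylation.

**Side chain (16 from 15 from 12 and 13).** The alkene C–CH3 bond and the bond from the silicon-bearing carbon to the CH2CH2 arm are cut. Carbometalation of silylalkyne 12 puts the metal on the silicon-bearing carbon, and oxirane 13 supplies the two-carbon arm.

## Alternatives that were turned down

**Alternative 1: backbone rearrangement.**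
- Disconnection: the C5–CH3 and C8a–CH3 bonds are made by migration. A decalin with methyl groups on C4a and C1, a tertiary carbinol at C5 and a C(CH3)2SiMe3 group on C2 would be ionised by a boron Lewis acid.
- Key step: CH3 (C4a to C5), H (C8a to C4a), CH3 (C1 to C8a) and H (C2 to C1) shift in sequence, and loss of silicon gives the isopropylidene group. The product is the hydroquinone diacetate methyl ester A1.
- For: four stereocentres follow from stereospecific anti 1,2-shifts. In particular, H arrives at C1 anti to the departing methyl, which guarantees the equatorial chain. On C1 control this alternative is stronger than the chosen route, which relies on a chair preference.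
- Against: four cations in series, each able to eliminate or stop early. The first cation sits next to the arylmethyl group, and a benzylic hydride shift gives a stabilised benzylic cation. The substrate is itself a decalin with five stereocentres and two quaternary carbons, and is no shorter to make than 27.
- Comparison: the chosen route generates one cation with one productive partner from a monocyclic precursor, and each stereocentre can be checked separately.

**Alternative 2: Dötz benzannulation.**
- Disconnection: the aromatic ring is built last from the terpenoid alkyne A4, the chromium carbene complex A3 and one carbonyl ligand.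
- Key step: three ring C–C bonds form, giving the 4-methoxyphenol A2 with the alkyl group and the methyl flanking the phenol carbon.
- For: it is more convergent, and the electron-rich arene is absent from every Lewis-acidic step. In the chosen route the arene is a competing π-nucleophile in the key step, so on this point the alternative is stronger.
- Against: A4 already contains the complete decalin, all five stereocentres and the isopropylidene group. The alternative says nothing about how ring A and the alkene are made. It adds a stoichiometric chromium reagent and a propargyl group on the hindered C5, and the end still needs ester hydrolysis and oxidation.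
- Comparison: the chosen route spends its key step on the real structural problem, and the arene enters at the start as part of the annulation that builds C5.

**Alternative 3: cationic chloro-olefin annulation.**
- Disconnection: the C8a–C1 bond. Protonation of a C8a=C8 ring alkene gives the tertiary C8a cation, which is trapped by a chloroalkene in the side arm.
- Key step: ring A closes as the C2 ketone A5 after hydrolysis, with a benzyloxypropyl chain on C1.
- For: a tertiary cation with a close precedent class. C1 is α to the ketone, so its configuration can be corrected by equilibration. On both points the alternative is as strong or stronger.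
- Against: the C2 ketone, flanked by the C1 stereocentre and close to the quaternary C8a, must then be turned into C=C(CH3)2. Isopropylidene ylides mainly enolise such ketones, and addition–dehydration sequences give alkene regioisomers. The chain needs debenzylation and two oxidations.
- Comparison: in the chosen route silicon fixes the alkene position in the ring-forming step itself, and the chain reaches the acid in two steps from the vinyl group.

Key step: step 13

Assumption: the sense of induction of the copper–diphosphine catalyst on dienone 11 cannot be predicted with certainty, so the ligand enantiomer that gives (4R,5S)-19 is used; 21 and 24–27 are carried as mixtures at centres that are erased later (the methyl-bearing enolisable carbon of 21, the carbinol carbon of 24–27).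

## Route

Step 1
Reactants: 1 4-methoxy-2-methylphenol
Product: 2 2-iodo-4-methoxy-6-methylphenol
Conditions: I2, NaHCO3, THF/H2O, 0 °C to rt
Reagents that add atoms: iodine, II
Why: Electrophilic aromatic iodination of the phenolate; the para position is blocked by OCH3, so the only site ortho to the strongest donor is C6.

Step 2
Reactants: 2 2-iodo-4-methoxy-6-methylphenol
Product: 3 1-iodo-2,5-dimethoxy-3-methylbenzene
Conditions: CH3I, K2CO3, acetone, reflux
Reagents that add atoms: iodomethane, CI
Why: Williamson O-methylation of the phenol; the aryl iodide is inert to these conditions.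

Step 3
Reactants: 3 1-iodo-2,5-dimethoxy-3-methylbenzene, 4 2-methylprop-2-en-1-ol
Product: 5 3-(2,5-dimethoxy-3-methylphenyl)-2-methylpropanal (racemic)
Conditions: Pd(OAc)2 (3 mol %), Bu4NCl, NaHCO3, DMF, 50 °C
Reagents that add atoms: none
Why: Heck arylation of an allylic alcohol under Jeffery conditions; the aryl group adds to the terminal alkene carbon and β-hydride elimination towards the carbinol carbon gives an enol that tautomerises to the saturated aldehyde.

Step 4
Reactants: 5 3-(2,5-dimethoxy-3-methylphenyl)-2-methylpropanal, 6 but-3-en-2-one
Product: 9 4-[(2,5-dimethoxy-3-methylphenyl)methyl]-4-methylcyclohex-2-en-1-one (racemic), via pyrrolidine enamine 7 (not isolated), via keto aldehyde 8 (not isolated)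
Conditions: pyrrolidine, PhMe, reflux (−H2O); 6, 0 °C to rt; then 4 M HCl, rt
Reagents that add atoms: none
Why: Stork enamine Michael addition, hydrolysis and intramolecular aldol condensation (Robinson-type annulation of an α-branched aldehyde), the standard entry to 4,4-disubstituted cyclohexenones; the aldehyde α-carbon becomes the quaternary C5.

Step 5
Reactants: 9 4-[(2,5-dimethoxy-3-methylphenyl)methyl]-4-methylcyclohex-2-en-1-one
Product: 11 4-[(2,5-dimethoxy-3-methylphenyl)methyl]-4-methylcyclohexa-2,5-dien-1-one, via silyl dienol ether 10 (not isolated)
Conditions: Me3SiOTf, Et3N, CH2Cl2, 0 °C; then Pd(OAc)2 (1.1 equiv), MeCN, rt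
Reagents that add atoms: none
Why: Saegusa–Ito oxidation; enolisation can only occur on the saturated side because the γ-carbon is quaternary, and palladation with β-hydride elimination installs the second enone double bond without the quinone-type oxidants that would attack the electron-rich benzyl group. The product is achiral, with a mirror plane through C=O and C5.

Step 6
Reactants: 12 trimethyl(prop-1-yn-1-yl)silane, 13 oxirane
Product: 15 4-methyl-3-(trimethylsilyl)pent-3-en-1-ol, via alkenyl Grignard reagent 14 (not isolated)
Conditions: CH3MgBr, Ni(acac)2 (10 mol %), Me3Al (10 mol %), THF, rt; then CuI (10 mol %), 13, −30 to 0 °C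
Reagents that add atoms: methylmagnesium bromide, C[Mg]Br
Why: Nickel-catalysed carbomagnesiation of a silylalkyne puts CH3 on the carbon remote from silicon and magnesium on the silicon-bearing carbon; both groups on the distal carbon are then methyl, so the configurational lability of the alkenyl Grignard reagent does not matter. Copper-catalysed opening of oxirane adds the two-carbon arm.

Step 7
Reactants: 15 4-methyl-3-(trimethylsilyl)pent-3-en-1-ol
Product: 16 (5-bromo-2-methylpent-2-en-3-yl)trimethylsilane
Conditions: CBr4, PPh3, CH2Cl2, 0 °C
Reagents that add atoms: tetrabromomethane, BrC(Br)(Br)Br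
Why: Appel bromination of a primary alcohol under neutral conditions, so the vinylsilane is not exposed to acid.

Step 8
Reactants: 16 (5-bromo-2-methylpent-2-en-3-yl)trimethylsilane, 11 4-[(2,5-dimethoxy-3-methylphenyl)methyl]-4-methylcyclohexa-2,5-dien-1-one
Product: 19 (4R,5S)-4-[(2,5-dimethoxy-3-methylphenyl)methyl]-4-methyl-5-[4-methyl-3-(trimethylsilyl)pent-3-en-1-yl]cyclohex-2-en-1-one, via Grignard reagent 17 (not isolated), via magnesium enolate 18 (not isolated)
Conditions: Mg, Et2O, reflux; then 11, CuBr·SMe2 (5 mol %), 1-[2-(diphenylphosphino)ferrocenyl]ethyldicyclohexylphosphine (Josiphos, 6 mol %, enantiomer chosen for (4R,5S)-19), t-BuOMe, −75 °C; aq. NH4Cl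
Reagents that add atoms: none
Why: Copper-catalysed asymmetric conjugate addition of a primary alkyl Grignard reagent to a prochiral cross-conjugated dienone (desymmetrisation); the chiral copper complex selects one of the two enantiotopic enone arms. The alkyl group enters anti to the arylmethyl group, which screens its face more than the methyl does, so the side chain at C4a ends up cis to the C5 methyl and both centres are fixed together.

Step 9
Reactants: 19 (4R,5S)-enone
Product: 21 (4S,5S)-4-[(2,5-dimethoxy-3-methylphenyl)methyl]-4,6-dimethyl-5-[4-methyl-3-(trimethylsilyl)pent-3-en-1-yl]cyclohex-2-en-1-one (C6 epimers), via lithium dienolate 20 (not isolated)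
Conditions: LDA, THF, −78 °C; CH3I, −78 to −30 °C
Reagents that add atoms: iodomethane, CI
Why: Kinetic enolate alkylation; the only acidic C–H of the enone is on the future C8a because C5 is quaternary, so the cross-conjugated dienolate forms regiospecifically and is C-methylated. The new centre becomes trigonal again in step 10.

Step 10
Reactants: 21 (4S,5S)-6-methyl enone, 22 prop-2-enal
Product: 24 (4S,5R,6R)-4-[(2,5-dimethoxy-3-methylphenyl)methyl]-6-(1-hydroxyprop-2-en-1-yl)-4,6-dimethyl-5-[4-methyl-3-(trimethylsilyl)pent-3-en-1-yl]cyclohex-2-en-1-one (carbinol epimers), via lithium dienolate 23 (not isolated)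
Conditions: LDA, THF, −78 to −40 °C; 22, −78 °C; AcOH, −78 °C
Reagents that add atoms: none
Why: Lithium enolate aldol addition; removal of the last α-hydrogen gives the fully substituted dienolate as the only possible enolate, and the enal reacts 1,2 at low temperature. Attack anti to the neighbouring C4a side chain creates the quaternary C8a with its methyl cis to that chain.

Step 11
Reactants: 24 aldol adduct
Product: 25 triethylsilyl ether of 24
Conditions: Et3SiCl, imidazole, DMF, rt
Reagents that add atoms: chlorotriethylsilane, CC[Si](Cl)(CC)CC
Why: Silyl ether protection; masking the aldol hydroxyl prevents retro-aldol cleavage of an alkoxide and consumption of cuprate in step 12.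

Step 12
Reactants: 25 triethylsilyl ether
Product: 27 (2R,3R,4S,5S)-4-[(2,5-dimethoxy-3-methylphenyl)methyl]-2-(1-hydroxyprop-2-en-1-yl)-2,4,5-trimethyl-3-[4-methyl-3-(trimethylsilyl)pent-3-en-1-yl]cyclohexan-1-one (carbinol epimers), via silyl enol ether 26 (not isolated)
Conditions: Me2CuLi (from CH3Li and CuI), Me3SiCl, THF, −78 to −40 °C; then HF·pyridine, THF, 0 °C
Reagents that add atoms: lithium dimethylcuprate, [Li+].C[Cu-]C
Why: Cuprate conjugate addition accelerated by Me3SiCl; axial attack on the half-chair that has the C4a side chain equatorial and the C5 methyl axial delivers CH3 to C6 anti to that methyl and trans to the side chain. HF·pyridine then cleaves the silyl enol ether and the triethylsilyl ether without touching the vinylsilane.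

Step 13
Reactants: 27 (2R,3R,4S,5S)-β-hydroxy ketone
Product: 28 (3S,4S,4aR,8R,8aR)-4-[(2,5-dimethoxy-3-methylphenyl)methyl]-8-ethenyl-3,4,8a-trimethyl-7-(propan-2-ylidene)octahydronaphthalen-1(2H)-one
Conditions: SnCl4 (2 equiv), CH2Cl2, −78 °C
Reagents that add atoms: none
Why: SnCl4 ionises the allylic carbinol to an allyl cation whose substituted terminus is the future C1; the silicon-bearing carbon of the tetrasubstituted vinylsilane attacks it ipso, and the tertiary β-silyl cation loses Me3Si+, so the C=C(CH3)2 bond appears in one defined position. The closest known reaction type is the vinylsilane-terminated cation–olefin cyclisation in the exocyclic mode, with allylic alcohols known as initiators from polyene cyclisations. Ring A closes 6-exo with respect to the vinylsilane; attack at the far allyl terminus would need an eight-membered ring and attack by the arene a seven-membered ring. The trans fusion is already fixed by the trans-diequatorial arms on C4a and C8a, so C1 is the only new stereocentre. It is set in a chair-like transition state with the CH=CH2 terminus equatorial and cis to the angular methyl, which avoids syn-axial contact with H-4a and the axial H on C3. Ionisation must outrun retro-aldol cleavage: no base is present, so the carbinol reacts as its Lewis acid complex and not as an alkoxide, and the temperature is kept low. Ipso attack is secured by the tertiary β-silyl cation it produces. The equatorial preference at C1 is the least secure element, because the crowded silicon-bearing carbon also presses on the equatorial position.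

Step 14
Reactants: 28 vinyl decalone
Product: 29 3-[(1R,4aR,5S,6S,8aR)-5-[(2,5-dimethoxy-3-methylphenyl)methyl]-5,6,8a-trimethyl-8-oxo-2-(propan-2-ylidene)decahydronaphthalen-1-yl]propanal
Conditions: Rh(acac)(CO)2 (1 mol %), BIPHEPHOS (3 mol %), CO/H2 (1:1, 10 bar), PhMe, 70 °C
Reagents that add atoms: carbon monoxide, [C-]#[O+]
Why: Rhodium-catalysed hydroformylation with a bulky bisphosphite; anti-Markovnikov hydrorhodation of the only monosubstituted alkene and CO insertion give the linear aldehyde. The tetrasubstituted alkene and the ketone are inert.

Step 15
Reactants: 29 keto aldehyde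
Product: 30 3-[(1R,4aR,5S,6S,8aR)-5-[(2,5-dimethoxy-3-methylphenyl)methyl]-5,6,8a-trimethyl-8-oxo-2-(propan-2-ylidene)decahydronaphthalen-1-yl]propanoic acid
Conditions: NaClO2, NaH2PO4, 2-methylbut-2-ene, t-BuOH/H2O, 0 °C to rt
Reagents that add atoms: sodium chlorite, [Na+].[O-]Cl=O
Why: Pinnick oxidation; chlorous acid converts the aldehyde into the acid, and the scavenger alkene removes HOCl before it can attack the arene or the isopropylidene group.

Step 16
Reactants: 30 keto acid
Product: 32 3-[(1S,4aR,5S,6S,8aR)-5-[(2,5-dimethoxy-3-methylphenyl)methyl]-5,6,8a-trimethyl-2-(propan-2-ylidene)decahydronaphthalen-1-yl]propanoic acid, via hydrazone 31 (not isolated)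
Conditions: N2H4·H2O, KOH, diethylene glycol, 130 then 200 °C; aq. HCl
Reagents that add atoms: none
Why: Wolff–Kishner reduction (Huang-Minlon procedure); the hydrazone loses N2 in hot alkali to leave the C8 methylene. The carboxylate is inert, C8a carries no hydrogen and C7 is not a stereocentre, and the isolated tetrasubstituted alkene no longer has the doubly allylic hydrogen that made this step unsafe at the stage of 28.

Step 17
Reactants: 32 dimethoxyarene acid
Product: 33 3-[(1S,4aR,5S,6S,8aR)-5,6,8a-trimethyl-5-[(5-methyl-3,6-dioxocyclohexa-1,4-dien-1-yl)methyl]-2-(propan-2-ylidene)decahydronaphthalen-1-yl]propanoic acid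
Conditions: (NH4)2Ce(NO3)6 (2.5 equiv), MeCN/H2O, 0 °C
Reagents that add atoms: water, O
Why: Oxidative demethylation of a 1,4-dimethoxyarene; two one-electron oxidations and attack of water give the quinone and two molecules of methanol. The arene is oxidised far more easily than the alkene or the acid.

## Compound list

1 | 4-methoxy-2-methylphenol | COc1ccc(O)c(C)c1 | starting material
2 | 2-iodo-4-methoxy-6-methylphenol | COc1cc(C)c(O)c(I)c1 | intermediate
3 | 1-iodo-2,5-dimethoxy-3-methylbenzene | COc1cc(C)c(OC)c(I)c1 | intermediate
4 | 2-methylprop-2-en-1-ol | C=C(C)CO | starting material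
5 | 3-(2,5-dimethoxy-3-methylphenyl)-2-methylpropanal (racemic) | COc1cc(C)c(OC)c(CC(C)C=O)c1 | intermediate
6 | but-3-en-2-one (methyl vinyl ketone) | CC(=O)C=C | starting material
7 | 1-[3-(2,5-dimethoxy-3-methylphenyl)-2-methylprop-1-en-1-yl]pyrrolidine | COc1cc(C)c(OC)c(CC(C)=CN2CCCC2)c1 | intermediate
8 | 2-[(2,5-dimethoxy-3-methylphenyl)methyl]-2-methyl-5-oxohexanal | COc1cc(C)c(OC)c(CC(C)(CCC(C)=O)C=O)c1 | intermediate
9 | 4-[(2,5-dimethoxy-3-methylphenyl)methyl]-4-methylcyclohex-2-en-1-one (racemic) | COc1cc(C)c(OC)c(CC2(C)CCC(=O)C=C2)c1 | intermediate
10 | {[4-[(2,5-dimethoxy-3-methylphenyl)methyl]-4-methylcyclohexa-1,5-dien-1-yl]oxy}trimethylsilane | COc1cc(C)c(OC)c(CC2(C)CC=C(O[Si](C)(C)C)C=C2)c1 | intermediate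
11 | 4-[(2,5-dimethoxy-3-methylphenyl)methyl]-4-methylcyclohexa-2,5-dien-1-one | COc1cc(C)c(OC)c(CC2(C)C=CC(=O)C=C2)c1 | intermediate
12 | trimethyl(prop-1-yn-1-yl)silane | CC#C[Si](C)(C)C | starting material
13 | oxirane | C1CO1 | starting material
14 | bromo[2-methyl-1-(trimethylsilyl)prop-1-en-1-yl]magnesium | CC(C)=C([Mg]Br)[Si](C)(C)C | intermediate
15 | 4-methyl-3-(trimethylsilyl)pent-3-en-1-ol | CC(C)=C(CCO)[Si](C)(C)C | intermediate
16 | (5-bromo-2-methylpent-2-en-3-yl)trimethylsilane | CC(C)=C(CCBr)[Si](C)(C)C | intermediate
17 | bromo[4-methyl-3-(trimethylsilyl)pent-3-en-1-yl]magnesium | CC(C)=C(CC[Mg]Br)[Si](C)(C)C | intermediate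
18 | bromomagnesium enolate from the 1,4-addition to 11 (enolate C=C towards the carbon next to the new side chain; configuration as in 19) | COc1cc(C)c(OC)c(C[C@]2(C)[C@@H](CCC(=C(C)C)[Si](C)(C)C)C=C(O[Mg]Br)C=C2)c1 | intermediate
19 | (4R,5S)-4-[(2,5-dimethoxy-3-methylphenyl)methyl]-4-methyl-5-[4-methyl-3-(trimethylsilyl)pent-3-en-1-yl]cyclohex-2-en-1-one (side chain cis to the ring methyl) | COc1cc(C)c(OC)c(C[C@]2(C)[C@@H](CCC(=C(C)C)[Si](C)(C)C)CC(=O)C=C2)c1 | intermediate
20 | lithium cross-conjugated dienolate of 19 | COc1cc(C)c(OC)c(C[C@]2(C)[C@@H](CCC(=C(C)C)[Si](C)(C)C)C=C(O[Li])C=C2)c1 | intermediate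
21 | (4S,5S)-4-[(2,5-dimethoxy-3-methylphenyl)methyl]-4,6-dimethyl-5-[4-methyl-3-(trimethylsilyl)pent-3-en-1-yl]cyclohex-2-en-1-one (C6 epimers) | COc1cc(C)c(OC)c(C[C@]2(C)[C@@H](CCC(=C(C)C)[Si](C)(C)C)C(C)C(=O)C=C2)c1 | intermediate
22 | prop-2-enal (acrolein) | C=CC=O | starting material
23 | lithium cross-conjugated dienolate of 21 (methyl on the enolate carbon) | COc1cc(C)c(OC)c(C[C@]2(C)[C@@H](CCC(=C(C)C)[Si](C)(C)C)C(C)=C(O[Li])C=C2)c1 | intermediate
24 | (4S,5R,6R)-4-[(2,5-dimethoxy-3-methylphenyl)methyl]-6-(1-hydroxyprop-2-en-1-yl)-4,6-dimethyl-5-[4-methyl-3-(trimethylsilyl)pent-3-en-1-yl]cyclohex-2-en-1-one (carbinol epimers; the two ring methyls and the side chain on one face) | COc1cc(C)c(OC)c(C[C@]2(C)[C@@H](CCC(=C(C)C)[Si](C)(C)C)[C@](C)(C(O)C=C)C(=O)C=C2)c1 | intermediate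
25 | triethylsilyl ether of 24, (4S,5R,6R) | COc1cc(C)c(OC)c(C[C@]2(C)[C@@H](CCC(=C(C)C)[Si](C)(C)C)[C@](C)(C(O[Si](CC)(CC)CC)C=C)C(=O)C=C2)c1 | intermediate
26 | trimethylsilyl enol ether of the methyl conjugate adduct of 25, still carrying the triethylsilyl ether (ring configuration as in 27) | COc1cc(C)c(OC)c(C[C@]2(C)[C@@H](CCC(=C(C)C)[Si](C)(C)C)[C@](C)(C(O[Si](CC)(CC)CC)C=C)C(O[Si](C)(C)C)=C[C@@H]2C)c1 | intermediate
27 | (2R,3R,4S,5S)-4-[(2,5-dimethoxy-3-methylphenyl)methyl]-2-(1-hydroxyprop-2-en-1-yl)-2,4,5-trimethyl-3-[4-methyl-3-(trimethylsilyl)pent-3-en-1-yl]cyclohexan-1-one (carbinol epimers) | COc1cc(C)c(OC)c(C[C@]2(C)[C@@H](CCC(=C(C)C)[Si](C)(C)C)[C@](C)(C(O)C=C)C(=O)C[C@@H]2C)c1 | intermediate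
28 | (3S,4S,4aR,8R,8aR)-4-[(2,5-dimethoxy-3-methylphenyl)methyl]-8-ethenyl-3,4,8a-trimethyl-7-(propan-2-ylidene)octahydronaphthalen-1(2H)-one | COc1cc(C)c(OC)c(C[C@]2(C)[C@H]3CCC(=C(C)C)[C@@H](C=C)[C@]3(C)C(=O)C[C@@H]2C)c1 | intermediate
29 | 3-[(1R,4aR,5S,6S,8aR)-5-[(2,5-dimethoxy-3-methylphenyl)methyl]-5,6,8a-trimethyl-8-oxo-2-(propan-2-ylidene)decahydronaphthalen-1-yl]propanal | COc1cc(C)c(OC)c(C[C@]2(C)[C@H]3CCC(=C(C)C)[C@@H](CCC=O)[C@]3(C)C(=O)C[C@@H]2C)c1 | intermediate
30 | 3-[(1R,4aR,5S,6S,8aR)-5-[(2,5-dimethoxy-3-methylphenyl)methyl]-5,6,8a-trimethyl-8-oxo-2-(propan-2-ylidene)decahydronaphthalen-1-yl]propanoic acid | COc1cc(C)c(OC)c(C[C@]2(C)[C@H]3CCC(=C(C)C)[C@@H](CCC(=O)O)[C@]3(C)C(=O)C[C@@H]2C)c1 | intermediate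
31 | hydrazone of 30 at the ring ketone | COc1cc(C)c(OC)c(C[C@]2(C)[C@H]3CCC(=C(C)C)[C@@H](CCC(=O)O)[C@]3(C)C(=NN)C[C@@H]2C)c1 | intermediate
32 | 3-[(1S,4aR,5S,6S,8aR)-5-[(2,5-dimethoxy-3-methylphenyl)methyl]-5,6,8a-trimethyl-2-(propan-2-ylidene)decahydronaphthalen-1-yl]propanoic acid | COc1cc(C)c(OC)c(C[C@]2(C)[C@H]3CCC(=C(C)C)[C@@H](CCC(=O)O)[C@]3(C)CC[C@@H]2C)c1 | intermediate
33 | 3-[(1S,4aR,5S,6S,8aR)-5,6,8a-trimethyl-5-[(5-methyl-3,6-dioxocyclohexa-1,4-dien-1-yl)methyl]-2-(propan-2-ylidene)decahydronaphthalen-1-yl]propanoic acid | CC1=CC(=O)C=C(C[C@]2(C)[C@H]3CCC(=C(C)C)[C@@H](CCC(=O)O)[C@]3(C)CC[C@@H]2C)C1=O | target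

## Step count and least certain steps

Total: 17 steps. Longest linear sequence: 15 steps (steps 1–5 and 8–17 from 1). The side-chain branch (steps 6 and 7) joins in step 8.

**Step 13 (key step).** The most likely failure is fragmentation of the β-hydroxy ketone by retro-aldol cleavage once tin is bound to the carbinol oxygen. Ionisation of a secondary allylic carbinol that carries an inductively deactivating β-keto group is slow, and cleavage relieves the strain of the quaternary C8a. A second concern is erosion of facial selectivity at the cation carbon, because the bulky silicon-bearing carbon disfavours an equatorial neighbour; the epimers would then have to be separated at 28. Fallback: the cation is generated from a halide that has no aldol oxygen. Setting out from 27, thionyl chloride in ether converts the carbinol with allylic transposition into the primary allylic chloride F1. Catalytic ZnCl2 in CH2Cl2 at low temperature ionises F1 to the same allyl cation, and closure with loss of the silyl group comes back to the route at 28.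

**Step 8.** The most likely failure is insufficient catalyst control at a β-carbon flanked by a quaternary centre (the uncatalysed Grignard addition competes and lowers the enantiomeric purity), together with incomplete discrimination between the methyl and arylmethyl faces. Fallback: C5 is set before the side chain is added. Setting out from 5 and 6, an enantioselective amine-catalysed version of the annulation (chiral proline sulfonamide) gives the (4R)-enone F2. Substrate-controlled conjugate addition of the cuprate made from 17 (CuBr·SMe2, Me3SiCl) gives the ketone F3. Kinetic silylation on the less hindered side (LDA, Me3SiCl) gives the silyl enol ether F4, and Pd(OAc)2 in MeCN comes back to the route at 19.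

**Step 10.** The most likely failure is incomplete or reversible addition at the fully substituted enolate carbon, with retro-aldol on warming or competing 1,4-addition to the enal. Fallback: a Lewis acid mediated and irreversible Mukaiyama aldol addition. Setting out from 21, Me3SiOTf and Et3N give the silyl dienol ether F5. Addition to 22 with TiCl4 in CH2Cl2 at −78 °C comes back to the route at 24 after aqueous work-up.

**Step 14.** The most likely failure is isomerisation of the vinyl group by the rhodium hydride. β-Hydride elimination from the branched alkyl towards the doubly allylic ring hydrogen gives a conjugated ethylidene diene that no longer hydroformylates, and the vinyl group next to a quaternary carbon reacts slowly. Fallback: hydroboration, oxidation and one-carbon homologation. Setting out from 28, 9-borabicyclo[3.3.1]nonane followed by H2O2/NaOH gives the primary alcohol F6. Dess–Martin periodinane gives the aldehyde F7. Wittig reaction with (methoxymethylene)triphenylphosphorane, which leaves the hindered ring ketone alone, gives the enol ether F8, and hydrolysis with dilute HCl in THF comes back to the route at 29.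

**Step 16.** The most likely failure is incomplete hydrazone formation at a carbonyl flanked by the quaternary C8a and screened by axial methyl groups, which returns ketone or gives azine. Partial cleavage of the aryl methyl ethers in hot alkali would be harmless, since step 17 removes them anyway. Fallback: stepwise radical deoxygenation. Setting out from 30, Me3SiCHN2 in MeOH/PhMe gives the keto methyl ester F9. NaBH4 in MeOH gives the hydroxy ester F10. KHMDS, CS2 and CH3I give the xanthate F11. Bu3SnH with azobisisobutyronitrile in refluxing toluene (Barton–McCombie deoxygenation) gives the methyl ester F12, and LiOH in THF/H2O comes back to the route at 32.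

## Further compounds

F1 | step 13 | (2S,3R,4S,5S)-2-[(E)-3-chloroprop-1-en-1-yl]-4-[(2,5-dimethoxy-3-methylphenyl)methyl]-2,4,5-trimethyl-3-[4-methyl-3-(trimethylsilyl)pent-3-en-1-yl]cyclohexan-1-one | COc1cc(C)c(OC)c(C[C@]2(C)[C@@H](CCC(=C(C)C)[Si](C)(C)C)[C@](C)(/C=C/CCl)C(=O)C[C@@H]2C)c1
F2 | step 8 | (4R)-4-[(2,5-dimethoxy-3-methylphenyl)methyl]-4-methylcyclohex-2-en-1-one | COc1cc(C)c(OC)c(C[C@]2(C)C=CC(=O)CC2)c1
F3 | step 8 | 4-[(2,5-dimethoxy-3-methylphenyl)methyl]-4-methyl-3-[4-methyl-3-(trimethylsilyl)pent-3-en-1-yl]cyclohexan-1-one (side chain cis to the ring methyl; configuration as in 19) | COc1cc(C)c(OC)c(C[C@]2(C)[C@@H](CCC(=C(C)C)[Si](C)(C)C)CC(=O)CC2)c1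
F4 | step 8 | trimethylsilyl enol ether of F3 on the side remote from the side chain | COc1cc(C)c(OC)c(C[C@]2(C)[C@@H](CCC(=C(C)C)[Si](C)(C)C)CC(O[Si](C)(C)C)=CC2)c1
F5 | step 10 | trimethylsilyl dienol ether of 21 (methyl on the enol carbon) | COc1cc(C)c(OC)c(C[C@]2(C)[C@@H](CCC(=C(C)C)[Si](C)(C)C)C(C)=C(O[Si](C)(C)C)C=C2)c1
F6 | step 14 | primary alcohol from anti-Markovnikov hydration of the vinyl group of 28 (2-hydroxyethyl in place of ethenyl) | COc1cc(C)c(OC)c(C[C@]2(C)[C@H]3CCC(=C(C)C)[C@@H](CCO)[C@]3(C)C(=O)C[C@@H]2C)c1
F7 | step 14 | aldehyde from F6 (2-oxoethyl in place of ethenyl) | COc1cc(C)c(OC)c(C[C@]2(C)[C@H]3CCC(=C(C)C)[C@@H](CC=O)[C@]3(C)C(=O)C[C@@H]2C)c1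
F8 | step 14 | methyl enol ether from F7 (3-methoxyprop-2-en-1-yl in place of ethenyl, E/Z mixture) | COc1cc(C)c(OC)c(C[C@]2(C)[C@H]3CCC(=C(C)C)[C@@H](CC=COC)[C@]3(C)C(=O)C[C@@H]2C)c1
F9 | step 16 | methyl ester of 30 | COc1cc(C)c(OC)c(C[C@]2(C)[C@H]3CCC(=C(C)C)[C@@H](CCC(=O)OC)[C@]3(C)C(=O)C[C@@H]2C)c1
F10 | step 16 | ring alcohol from reduction of the ketone of F9 (carbinol epimers) | COc1cc(C)c(OC)c(C[C@]2(C)[C@H]3CCC(=C(C)C)[C@@H](CCC(=O)OC)[C@]3(C)C(O)C[C@@H]2C)c1
F11 | step 16 | S-methyl xanthate of F10 | COc1cc(C)c(OC)c(C[C@]2(C)[C@H]3CCC(=C(C)C)[C@@H](CCC(=O)OC)[C@]3(C)C(OC(=S)SC)C[C@@H]2C)c1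
F12 | step 16 | methyl ester of 32 | COc1cc(C)c(OC)c(C[C@]2(C)[C@H]3CCC(=C(C)C)[C@@H](CCC(=O)OC)[C@]3(C)CC[C@@H]2C)c1
A1 | alternative 1 | hydroquinone diacetate methyl ester of the rearranged skeleton (2,5-diacetoxy-3-methylbenzyl group on C5, methyl propanoate on C1) | CC(=O)Oc1cc(C)c(OC(C)=O)c(C[C@]2(C)[C@H]3CCC(=C(C)C)[C@@H](CCC(=O)OC)[C@]3(C)CC[C@@H]2C)c1
A2 | alternative 2 | 4-methoxyphenol form of the target methyl ester (2-hydroxy-5-methoxy-3-methylbenzyl group on C5) | COc1cc(C)c(O)c(C[C@]2(C)[C@H]3CCC(=C(C)C)[C@@H](CCC(=O)OC)[C@]3(C)CC[C@@H]2C)c1
A3 | alternative 2 | pentacarbonyl[(E)-1-methoxybut-2-enylidene]chromium | COC(=[Cr](=C=O)(=C=O)(=C=O)(=C=O)=C=O)/C=C/C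
A4 | alternative 2 | methyl 3-[(1S,4aR,5S,6S,8aR)-5,6,8a-trimethyl-2-(propan-2-ylidene)-5-(prop-2-yn-1-yl)decahydronaphthalen-1-yl]propanoate | C#CC[C@]1(C)[C@H]2CCC(=C(C)C)[C@@H](CCC(=O)OC)[C@]2(C)CC[C@@H]1C
A5 | alternative 3 | trans-decalone with the ketone on C2 and a 3-(benzyloxy)propyl chain on C1 | COc1cc(C)c(OC)c(C[C@]2(C)[C@H]3CCC(=O)[C@@H](CCCOCc4ccccc4)[C@]3(C)CC[C@@H]2C)c1
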